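**Retrosynthetic overview**
1. Feature used: the ring O1–C2–C3–C3a–C7a, with its trans aryl (C2) and methyl (C3) groups, is a β-methyl-γ-aryl-γ-butyrolactone in disguise (C7a = lactone carbonyl, C3a = α-carbon). The carbocycle C3a–C4–C5–C6–C7–C7a is grown onto it.
2. Last disconnections: C3a=C4 (loss of water from a C4 carbinol) and the enol ether O1–C7a=C7 lead back to a hydroxy-1,3-diketone, which is opened at C7–C7a to a C6 methyl ketone and the lactone.
3. Key disconnection: C3–CH3 and C3a–C4, giving an (S)-γ-aryl butenolide, Me2CuLi and an α-quaternary aldehyde that carries C4–C7, the C5 stereocentre with its allyl and methoxy groups, and C6 as a dimethyl ketal.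
4. Aldehyde: acylation of methyl methoxyacetate, Noyori hydrogenation and Fráter–Seebach allylation set C5. Butenolide: asymmetric propiolate addition to 3,4,5-trimethoxybenzaldehyde, semihydrogenation, lactonisation.
5. Ring order: five-membered oxygen ring first (as the butenolide, step 2), six-membered carbocycle second (step 12), last double bond in step 13.

Key step: step 10

Remark: atom labels (O1, C2, C3, C3a, C4–C7, C7a) are those of the target and are used for all intermediates; the C4 carbinol centre formed in step 10 is carried as both epimers and, like C3a, is removed in step 13.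

**Step 1**
Reactants: 1 3,4,5-trimethoxybenzaldehyde; 2 methyl propiolate
Product: 3 methyl (R)-4-hydroxy-4-(3,4,5-trimethoxyphenyl)but-2-ynoate
Conditions: 2, ZnEt2, HMPA, CH2Cl2, rt; (S)-BINOL (40 mol%), Ti(OiPr)4 (1 equiv); then 1, rt
Reagents that add atoms: none
Why: BINOL–titanium-catalysed addition of the zinc acetylide of methyl propiolate to an aryl aldehyde (catalytic asymmetric alkynylation), in which (S)-BINOL should deliver the alkynyl group to the Si face and so set C2 as the (R)-propargylic carbinol (the antipodal ligand is at hand if the sense has to be corrected).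

**Step 2**
Reactants: 3 methyl (R)-4-hydroxy-4-(3,4,5-trimethoxyphenyl)but-2-ynoate
Product: 5 (S)-5-(3,4,5-trimethoxyphenyl)furan-2(5H)-one, via Z-hydroxy enoate 4 (not isolated)
Conditions: H2 (1 atm), Pd/CaCO3–Pb(OAc)2 (Lindlar catalyst), quinoline (cat.), EtOAc, rt; then pyridinium p-toluenesulfonate (cat.), CH2Cl2, rt
Reagents that add atoms: none
Why: Lindlar semihydrogenation gives the Z-enoate, whose cis-disposed hydroxyl and ester groups close to the butenolide by lactonisation, while the C2 centre is untouched because no base able to remove the γ-hydrogen is present.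

**Step 3**
Reactants: 6 methyl methoxyacetate; 7 N-methoxy-N-methylacetamide
Product: 8 methyl 2-methoxy-3-oxobutanoate (racemic)
Conditions: 6 (2 equiv), LiN(iPr)2 (2 equiv), THF, −78 °C; then 7 (1 equiv), −78 → 0 °C
Reagents that add atoms: none
Why: Crossed Claisen-type acylation of the lithium enolate of the α-methoxy ester by an N-methoxy-N-methylamide, whose chelated tetrahedral adduct prevents over-reaction and releases the β-keto ester only on work-up.

**Step 4**
Reactants: 8 methyl 2-methoxy-3-oxobutanoate
Product: 9 methyl (3R)-3-hydroxy-2-methoxybutanoate (both C2 epimers)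
Conditions: H2 (50 atm), RuCl2[(R)-BINAP] (0.5 mol%), MeOH, 50 °C
Reagents that add atoms: none
Why: Noyori asymmetric hydrogenation of a β-keto ester, in which ester and methoxy chelation place the substrate on the (R)-BINAP catalyst in the same way, so that hydride should arrive on the ketone face giving the (3R)-carbinol (the configuration at C2 does not matter because it is planarised in step 5).

**Step 5**
Reactants: 9 methyl (3R)-3-hydroxy-2-methoxybutanoate; 10 allyl bromide
Product: 11 methyl (2S)-2-[(1R)-1-hydroxyethyl]-2-methoxypent-4-enoate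
Conditions: LiN(iPr)2 (2.3 equiv), THF, −78 → −20 °C; then 10, DMPU, −78 → −10 °C
Reagents that add atoms: none
Why: Fráter–Seebach alkylation, in which the chelated lithium alkoxide–enolate dianion offers allyl bromide the face anti to the carbinol methyl group, so that the (R)-carbinol centre sets the quaternary carbon (future C5) as (S) and any minor diastereomer can be removed by chromatography.

**Step 6**
Reactants: 11 methyl (2S)-2-[(1R)-1-hydroxyethyl]-2-methoxypent-4-enoate
Product: 12 methyl (S)-2-acetyl-2-methoxypent-4-enoate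
Conditions: Dess–Martin periodinane, CH2Cl2, rt
Reagents that add atoms: none
Why: Dess–Martin oxidation of the secondary alcohol to the methyl ketone (future C6 and C7), which cannot epimerise the quaternary α-carbon and leaves the terminal alkene alone.

**Step 7**
Reactants: 12 methyl (S)-2-acetyl-2-methoxypent-4-enoate
Product: 13 methyl (S)-2-(1,1-dimethoxyethyl)-2-methoxypent-4-enoate
Conditions: HC(OMe)3, MeOH, TsOH·H2O (cat.), 50 °C
Reagents that add atoms: trimethyl orthoformate, COC(OC)OC; methanol, CO
Why: Acid-catalysed ketalisation driven by the orthoformate as water scavenger masks the ketone, which is activated by its α-methoxy and α-ester groups, while ester and alkene are inert.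

**Step 8**
Reactants: 13 methyl (S)-2-(1,1-dimethoxyethyl)-2-methoxypent-4-enoate
Product: 14 (R)-2-(1,1-dimethoxyethyl)-2-methoxypent-4-en-1-ol
Conditions: LiAlH4, Et2O, 0 °C
Reagents that add atoms: none
Why: Hydride reduction of the ester to the primary alcohol, to which ketal, ether and alkene are stable.

**Step 9**
Reactants: 14 (R)-2-(1,1-dimethoxyethyl)-2-methoxypent-4-en-1-ol
Product: 15 (R)-2-(1,1-dimethoxyethyl)-2-methoxypent-4-enal
Conditions: nPr4N[RuO4] (5 mol%), N-methylmorpholine N-oxide, 4 Å MS, CH2Cl2, rt
Reagents that add atoms: none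
Why: Ley–Griffith oxidation under neutral conditions gives the aldehyde without endangering the acid-labile ketal, and the aldehyde has no α-hydrogen so it can neither enolise nor epimerise.

**Step 10**
Reactants: 5 (S)-5-(3,4,5-trimethoxyphenyl)furan-2(5H)-one; 15 (R)-2-(1,1-dimethoxyethyl)-2-methoxypent-4-enal
Product: 18 (3R,4S,5S)-3-[(2R)-2-(1,1-dimethoxyethyl)-1-hydroxy-2-methoxypent-4-en-1-yl]-4-methyl-5-(3,4,5-trimethoxyphenyl)dihydrofuran-2(3H)-one (C4 carbinol epimers), via lithium dimethylcuprate 16 (not isolated), via lithium lactone enolate 17 (not isolated)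
Conditions: CuI (1.05 equiv), MeLi (2.1 equiv), Et2O, 0 °C; 5 in THF, −78 °C; then 15 (1.2 equiv), THF, −78 °C; aq NH4Cl
Reagents that add atoms: methyllithium, [Li]C
Why: Lithium dimethylcuprate, formed from CuI and two equivalents of MeLi, adds 1,4 to butenolide 5 (π-complex, oxidative addition at the β-carbon, reductive elimination) on the face opposite the C2 aryl group, which fixes the 2,3-trans relationship and C3 as (S). The lithium lactone enolate 17 released in this way then attacks the aldehyde carbon of 15 on the face opposite the new C3 methyl group and forms C3a–C4; the closest known reaction type is the tandem conjugate addition–aldol trapping (three-component coupling) of butenolides. No ring is closed in this step. C3 is controlled by the C2 aryl group, C3a by the C3 methyl group (3,3a-trans), C5 arrives intact in 15, and the C4 carbinol is left uncontrolled because C3a and C4 both become sp2 in step 13. The step needs 1,4-addition to win over removal of the acidic γ-hydrogen at C2 and the enolate to be captured at carbon and not by a proton; the low basicity of the cuprate at −78 °C secures the first, and the lack of α-hydrogens in 15 together with the ketal on C6 secures the second.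

**Step 11**
Reactants: 18 aldol adduct (ketal)
Product: 19 (3R,4S,5S)-3-[(2R)-2-acetyl-1-hydroxy-2-methoxypent-4-en-1-yl]-4-methyl-5-(3,4,5-trimethoxyphenyl)dihydrofuran-2(3H)-one (C4 carbinol epimers)
Conditions: 2 M HCl, THF, rt
Reagents that add atoms: water, O
Why: Acid-catalysed hydrolysis of the dimethyl ketal frees the methyl ketone (C6, C7) under conditions too mild to dehydrate the β-hydroxy lactone or to ionise the benzylic C2–O bond.

**Step 12**
Reactants: 19 hydroxy keto lactone
Product: 21 (2S,3S,3aR,5R)-5-allyl-4-hydroxy-5-methoxy-3-methyl-2-(3,4,5-trimethoxyphenyl)-3,3a,4,5-tetrahydrobenzofuran-6(2H)-one (C4 epimers), via hydroxy diketone 20 (not isolated)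
Conditions: LiN(SiMe3)2 (3.2 equiv), THF, −78 → 0 °C; 1 M HCl; then camphorsulfonic acid (10 mol%), 4 Å MS, CH2Cl2, rt
Reagents that add atoms: none
Why: Intramolecular Claisen (Dieckmann-type) acylation in which excess base at −78 °C converts the C4 hydroxyl to its alkoxide and the only enolisable ketone position, the C7 methyl group, to its enolate, which closes the six-membered ring onto the lactone carbonyl C7a (6-exo-trig), after which acid re-closes the freed C2 hydroxyl onto C7a as the conjugated enol ether O1–C7a=C7–C6=O with loss of water, C2, C3 and C5 taking no part.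

**Step 13**
Reactants: 21 hydroxy vinylogous ester
Product: 23 (2S,3S,5R)-5-allyl-5-methoxy-3-methyl-2-(3,4,5-trimethoxyphenyl)-2,3-dihydrobenzofuran-6(5H)-one (target), via C4 mesylate 22 (not isolated)
Conditions: MsCl, Et3N, CH2Cl2, 0 °C; then DBU, 0 °C → rt
Reagents that add atoms: none
Why: Mesylation of the C4 hydroxyl followed by base-induced 1,2-elimination of the only available β-hydrogen, H3a (which is the γ-hydrogen of the vinylogous ester), installs C3a=C4 without acid or heat, which could cause allyl migration in the dienone.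

**Compound list**
1 | 3,4,5-trimethoxybenzaldehyde | COc1cc(C=O)cc(OC)c1OC | starting material
2 | methyl propiolate | C#CC(=O)OC | starting material
3 | methyl (R)-4-hydroxy-4-(3,4,5-trimethoxyphenyl)but-2-ynoate | COC(=O)C#C[C@H](O)c1cc(OC)c(OC)c(OC)c1 | intermediate
4 | methyl (S,Z)-4-hydroxy-4-(3,4,5-trimethoxyphenyl)but-2-enoate | COC(=O)/C=C\[C@H](O)c1cc(OC)c(OC)c(OC)c1 | intermediate (not isolated)
5 | (S)-5-(3,4,5-trimethoxyphenyl)furan-2(5H)-one | O=C1C=C[C@@H](c2cc(OC)c(OC)c(OC)c2)O1 | intermediate
6 | methyl methoxyacetate | COCC(=O)OC | starting material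
7 | N-methoxy-N-methylacetamide | CC(=O)N(C)OC | starting material
8 | methyl 2-methoxy-3-oxobutanoate (racemic) | CC(=O)C(OC)C(=O)OC | intermediate
9 | methyl (3R)-3-hydroxy-2-methoxybutanoate (C2 epimers) | C[C@@H](O)C(OC)C(=O)OC | intermediate
10 | allyl bromide | C=CCBr | starting material
11 | methyl (2S)-2-[(1R)-1-hydroxyethyl]-2-methoxypent-4-enoate | C=CC[C@@]([C@@H](C)O)(OC)C(=O)OC | intermediate
12 | methyl (S)-2-acetyl-2-methoxypent-4-enoate | C=CC[C@@](C(C)=O)(OC)C(=O)OC | intermediate
13 | methyl (S)-2-(1,1-dimethoxyethyl)-2-methoxypent-4-enoate | C=CC[C@@](C(C)(OC)OC)(OC)C(=O)OC | intermediate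
14 | (R)-2-(1,1-dimethoxyethyl)-2-methoxypent-4-en-1-ol | C=CC[C@@](C(C)(OC)OC)(OC)CO | intermediate
15 | (R)-2-(1,1-dimethoxyethyl)-2-methoxypent-4-enal | C=CC[C@@](C(C)(OC)OC)(OC)C=O | intermediate
16 | lithium dimethylcuprate | [Li+].C[Cu-]C | intermediate (not isolated)
17 | lithium (4S,5S)-4-methyl-5-(3,4,5-trimethoxyphenyl)-4,5-dihydrofuran-2-olate | [Li+].[O-]C1=C[C@H](C)[C@@H](c2cc(OC)c(OC)c(OC)c2)O1 | intermediate (not isolated)
18 | (3R,4S,5S)-3-[(2R)-2-(1,1-dimethoxyethyl)-1-hydroxy-2-methoxypent-4-en-1-yl]-4-methyl-5-(3,4,5-trimethoxyphenyl)dihydrofuran-2(3H)-one (carbinol epimers) | O=C1O[C@H](c2cc(OC)c(OC)c(OC)c2)[C@@H](C)[C@@H]1C(O)[C@](OC)(CC=C)C(C)(OC)OC | intermediate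
19 | (3R,4S,5S)-3-[(2R)-2-acetyl-1-hydroxy-2-methoxypent-4-en-1-yl]-4-methyl-5-(3,4,5-trimethoxyphenyl)dihydrofuran-2(3H)-one (carbinol epimers) | O=C1O[C@H](c2cc(OC)c(OC)c(OC)c2)[C@@H](C)[C@@H]1C(O)[C@](OC)(CC=C)C(C)=O | intermediate
20 | (4R,6R)-4-allyl-5-hydroxy-6-[(1S,2S)-1-hydroxy-1-(3,4,5-trimethoxyphenyl)propan-2-yl]-4-methoxycyclohexane-1,3-dione (C5 epimers; in equilibrium with enol and hemiketal forms) | C=CC[C@@]1(OC)C(O)[C@@H]([C@H](C)[C@H](O)c2cc(OC)c(OC)c(OC)c2)C(=O)CC1=O | intermediate (not isolated)
21 | (2S,3S,3aR,5R)-5-allyl-4-hydroxy-5-methoxy-3-methyl-2-(3,4,5-trimethoxyphenyl)-3,3a,4,5-tetrahydrobenzofuran-6(2H)-one (C4 epimers) | C=CC[C@@]1(OC)C(O)[C@@H]2C(=CC1=O)O[C@H](c1cc(OC)c(OC)c(OC)c1)[C@H]2C | intermediate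
22 | (2S,3S,3aR,5R)-5-allyl-5-methoxy-3-methyl-6-oxo-2-(3,4,5-trimethoxyphenyl)-2,3,3a,4,5,6-hexahydrobenzofuran-4-yl methanesulfonate (C4 epimers) | C=CC[C@@]1(OC)C(OS(C)(=O)=O)[C@@H]2C(=CC1=O)O[C@H](c1cc(OC)c(OC)c(OC)c1)[C@H]2C | intermediate (not isolated)
23 | (2S,3S,5R)-5-allyl-5-methoxy-3-methyl-2-(3,4,5-trimethoxyphenyl)-2,3-dihydrobenzofuran-6(5H)-one | C=CC[C@@]1(OC)C=C2C(=CC1=O)O[C@H](c1cc(OC)c(OC)c(OC)c1)[C@H]2C | target

**Step count and risks**
Total: 13 steps. Longest linear sequence: 11 steps (steps 3–13, from methyl methoxyacetate 6); the butenolide branch is 2 steps.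

Most likely to fail:

1. Step 10. The hindered α-quaternary aldehyde may capture the enolate too slowly, so that proton transfer, reversal of the aldol on warming, methyl transfer to the aldehyde, or loss of C2 configuration by γ-deprotonation compete. Fallback, setting out from 5 and returning at 18: the two bond formations are separated. 5 is treated with Me2CuLi alone and the enolate is protonated at −78 °C to give (4S,5S)-4-methyl-5-(3,4,5-trimethoxyphenyl)dihydrofuran-2(3H)-one F1, which is isolated. F1 is then deprotonated with LiN(iPr)2 in THF at −78 °C, which regenerates enolate 17 free of copper species, and this is transmetalated with ZnCl2 and added to 15 in a directed aldol addition, again anti to the C3 methyl group, to give 18.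

2. Step 12. The C4 alkoxide may fragment by retro-aldol cleavage (C4–C5 or C3a–C4) faster than the C7 enolate closes onto the lactone, or enolisation may occur at C3a. Fallback, setting out from 19 and returning at 21: the C4 hydroxyl is silylated first (Et3SiOTf, 2,6-lutidine, CH2Cl2, −78 °C) to give (3R,4S,5S)-3-[(2R)-2-acetyl-2-methoxy-1-(triethylsilyloxy)pent-4-en-1-yl]-4-methyl-5-(3,4,5-trimethoxyphenyl)dihydrofuran-2(3H)-one F2, so that no alkoxide is present during ring closure. LiN(SiMe3)2 then gives (4R,6R)-4-allyl-6-[(1S,2S)-1-hydroxy-1-(3,4,5-trimethoxyphenyl)propan-2-yl]-4-methoxy-5-(triethylsilyloxy)cyclohexane-1,3-dione F3, and camphorsulfonic acid in wet CH2Cl2 removes the silyl group and closes the enol ether to 21.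

3. Step 5. Formation of the fully substituted alkoxide–enolate dianion may be incomplete or accompanied by retro-aldol cleavage, and the α-methoxy group may lower the facial selectivity. Fallback, setting out from 8 and returning at 12 (bypassing 9 and 11): 8 is allylated directly at C2 in a catalytic asymmetric Tsuji–Trost reaction (allyl acetate, Pd2(dba)3, a chiral trans-1,2-diaminocyclohexane-derived bis(2-diphenylphosphinobenzamide) ligand, mild base), the α-methoxy group helping to fix the enolate geometry by chelation. The ligand enantiomer is chosen, and the enantiomeric purity judged, by comparison with 12 made through 11. No new compound is made (F0).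

**Further compounds**
F1 | step 10 | (4S,5S)-4-methyl-5-(3,4,5-trimethoxyphenyl)dihydrofuran-2(3H)-one | O=C1C[C@H](C)[C@@H](c2cc(OC)c(OC)c(OC)c2)O1
F2 | step 12 | (3R,4S,5S)-3-[(2R)-2-acetyl-2-methoxy-1-(triethylsilyloxy)pent-4-en-1-yl]-4-methyl-5-(3,4,5-trimethoxyphenyl)dihydrofuran-2(3H)-one | O=C1O[C@H](c2cc(OC)c(OC)c(OC)c2)[C@@H](C)[C@@H]1C(O[Si](CC)(CC)CC)[C@](OC)(CC=C)C(C)=O
F3 | step 12 | (4R,6R)-4-allyl-6-[(1S,2S)-1-hydroxy-1-(3,4,5-trimethoxyphenyl)propan-2-yl]-4-methoxy-5-(triethylsilyloxy)cyclohexane-1,3-dione | C=CC[C@@]1(OC)C(O[Si](CC)(CC)CC)[C@@H]([C@H](C)[C@H](O)c2cc(OC)c(OC)c(OC)c2)C(=O)CC1=O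
F0 | step 5 | none | none
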